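# Proposed synthesis of CNP0323250.1 through a temporary cis-fused lactone

## The problem

Compound 18 is a 2,3-dihydrobenzofuran with no carbocyclic skeleton to build. The difficulty lies in two adjacent stereocentres, C2 and C3 (both R, substituents cis), and in four oxygen functions that must each end with a different group. C2 carries a 3-acetoxyprop-1-en-2-yl group, C3 an angelate, C5 an acetyl group and C6 a free phenol hydrogen-bonded to that ketone.

The C3 oxygen is benzylic, para to the C6 oxygen and ortho to O1. A C3 ester therefore ionizes easily, and loss of the C2 proton then aromatizes the heterocycle to a benzofuran. The danger is greatest while the acetyl group is masked and the ring is electron-rich. The angelate is the Z isomer and drifts to the tiglate under base, nucleophiles or long heating. The aryl ketone does not survive hydride reagents unprotected.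

C3 is the centre a catalyst can set cleanly, as the carbinol of a coumaranone. It can then control C2 if the C2 substituent is delivered from a tether on the C3 oxygen. The structure invites this: the C3 oxygen and the propen-2-yl carbon on C2 are cis, and the acetoxymethyl carbon is a carboxyl carbon at the alcohol level. The C3 oxygen, that carbon, the propen-2-yl carbon, C2 and C3 are thus the five ring atoms of an opened cis-fused α-methylene-γ-butyrolactone. The C2–H bond that must be replaced lies next to O1 and is activated toward an electrophilic carbene.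

## Retrosynthesis

**18 to 17, then to 14 and 15.** The last bond cut is O–Si at C6, and before it the C3 O–acyl bond. Freeing the phenol last means it appears only once the acetyl group is there to tie it up by hydrogen bonding. A free phenoxide para to the C3 ester on a ketal-bearing ring would expel the angelate. The angelate is attached as late as possible because it is the most isomerization-prone group. It comes from alcohol 14 and angelic acid 15 through the mixed anhydride 16. The forward acylation must not touch the Z geometry and must not ionize C3.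

**14 to 13 to 12.** The acetyl group is unmasked from the dioxolane of 13 before the angelate is made. This is chosen over a final ketal hydrolysis because the acetyl group lowers the electron density of the ring before an ionizable C3 ester exists. The primary acetate of 13 is cut back to diol 12. This asks only that a primary allylic alcohol be acylated ahead of a hindered secondary benzylic one.

**12 to 11.** The two hydroxyl groups of 12 are reconnected through a carbonyl to the cis-fused α-methylene lactone 11. Nothing is simplified in atom count. The gain is that the cis relation of C2 and C3 becomes a ring fusion that can only be cis, and the allylic oxygen arrives as the lactone carbonyl. No late allylic oxidation in the presence of an angelate is then needed. The forward step is an exhaustive hydride reduction that must spare the exocyclic alkene.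

**11 to 10.** The exocyclic C=CH2 bond is cut to the α-phosphono lactone 10 and a one-carbon aldehyde. The phosphonate is preferred over a bare lactone enolate because its carbanion forms under carbonate base. It also serves as the second acceptor group that the carbene step needs.

**10 to 9 (key disconnection).** The bond from C2 to the future propen-2-yl carbon is cut. The lactone opens to the diazophosphonoacetate 9 of a C3 carbinol with an unsubstituted C2 methylene group. One C–C bond, one ring and the C2 stereocentre are removed at a stroke. This is preferred over cuts at C2–C3 or O1–C2, which would have to create both stereocentres without an internal reference. The forward step must put the carbene into the C2–H bond cis to the ester, not into C3–H or the arene.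

**9 to 8 to 6 and 7.** The diazo group is removed (diazo transfer in the forward sense). The ester C–O bond is then cut to the (3R)-alcohol 6 and 2-(diethoxyphosphoryl)acetic acid 7. Both are routine and leave a single stereocentre.

**6 to 5 to 4 to 3.** The C3–H bond is cut to the coumaranone 5, so that the only stereocentre comes from an enantioselective ketone reduction. For this the acetyl group must already be masked (ketal 5 from 4) and the phenol capped (4 from 3). The reduction then meets one carbonyl only. The forward ketalization has to tell the acetyl carbonyl from the ring carbonyl.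

**3 to 2 to 1.** The O1–C2 bond is cut to the bromomethyl ketone 2, and the C–Br bond to the symmetric diketone 1. The symmetry of 1 means that either acetyl group may be brominated and the one left over becomes the C5 acetyl of the target. The forward task is to stop at monobromination.

## Roads not taken

**Alternative 1: ring contraction of a chroman by 1,2-oxygen shift.** The cut is the O1–C2 bond, traced to a 2,2-dimethylchroman. In the forward step the C3 hydroxyl of the cis hydroxy angelate A1 is activated (Tf2O, 2,6-lutidine). O1 migrates from the dimethyl-bearing carbon to C3 with inversion, and the tertiary cation loses a proton to give the isopropenyl compound A2.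

- Merits: the skeleton comes from a chromene in very few steps, an asymmetric dihydroxylation sets both stereocentres catalytically, and the shift is stereospecific.
- Weak points: A2 has a methyl group where the target has CH2OAc. A late allylic oxidation would have to pick that methyl over the two allylic methyls of the angelate. In A1 the angeloyl group sits next to a cis hydroxyl and can migrate. The C4 hydrogen is anti to the leaving group, so hydride shift competes with oxygen shift.
- Comparison: this road is shorter to the ring system and sets both centres in one catalytic step, and the chosen plan cannot match that. The chosen plan sets against it that the allylic oxygen arrives at the right carbon as the lactone carbonyl. It also separates the C3 oxygen from the primary one without selective acylation of a cis diol.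

**Alternative 2: ring-contracting [2,3]-Wittig rearrangement.** The cut is the C2–C3 bond. A chiral lithium amide removes a benzylic proton from the eight-membered cyclic enol ether A3. The carbanion attacks the enol ether carbon across the ring as the O–CH2 bond breaks, giving the cis alcohol A4.

- Merits: C2–C3, both stereocentres and the isopropenyl group form in one step, and the product is a free C3 alcohol.
- Weak points: the medium ring with its Z enol ether has to be made. Enantiocontrol depends on a base telling two enantiotopic protons apart, which is less dependable than ketone transfer hydrogenation. [1,2]-Shift and ring metalation compete. A4 again lacks the allylic oxygen.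
- Comparison: if it worked it would be shorter and more convergent than the chosen plan. A4 differs from diol 12 only by the missing allylic hydroxyl and could join the route there after an allylic oxidation. The chosen plan offers a predictable source of absolute configuration and needs no oxidation of the side chain.

**Alternative 3: oxidative benzylic lactonization.** The cut is the C3–O bond. DDQ abstracts hydride from C3 of the acrylic acid A5 and the carboxyl group captures the cation to give A6, which is identical with lactone 11.

- Merits: it reaches 11 by one C–O bond formation, shares the whole endgame and avoids diazo compounds.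
- Weak points: DDQ is the classic reagent for dehydrogenating 2,3-dihydrobenzofurans to benzofurans. Once the C3 cation forms, loss of the C2 proton competes directly with lactonization. The cation is supported by a silyloxy group that can be lost. A5 needs its C2 centre from a separate asymmetric step and a twofold oxidation of a methyl group.
- Comparison: if aromatization could be suppressed this would be the shortest way to 11. The chosen plan carries C3 at the correct oxidation level from the coumaranone onward, so no oxidant ever meets the dihydrobenzofuran.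

Key step: step 8

Assumption: RuCl(p-cymene)[(S,S)-TsDPEN] is taken to reduce coumaranone 5 with the facial sense known for 1-indanone and chroman-4-one; because C2 carries oxygen this arrangement is named (3R), and the mirror-image catalyst would serve if the sense proved opposite.

## Route

Step 1
Reactants: 1 1,1'-(4,6-dihydroxy-1,3-phenylene)diethanone
Product: 2 1-(5-acetyl-2,4-dihydroxyphenyl)-2-bromoethan-1-one
Conditions: CuBr2 (2 equiv), EtOAc/CHCl3, reflux
Reagents that add atoms: CuBr2 (divalent copper), SMILES Br[Cu]Br
Why: α-Bromination of an aryl methyl ketone with CuBr2, which acts through the enol and is known to spare hydroxylated rings; two equivalents per molecule of the symmetric diketone should hold the reaction at one acetyl group, with unchanged 1 recovered.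

Step 2
Reactants: 2 1-(5-acetyl-2,4-dihydroxyphenyl)-2-bromoethan-1-one
Product: 3 5-acetyl-6-hydroxybenzofuran-3(2H)-one
Conditions: NaOAc, EtOH, reflux
Reagents that add atoms: none
Why: Intramolecular Williamson O-alkylation (5-exo-tet) of the ortho phenol on the bromomethyl ketone, the standard coumaranone closure; the second phenol cannot reach the bromide.

Step 3
Reactants: 3 5-acetyl-6-hydroxybenzofuran-3(2H)-one
Product: 4 5-acetyl-6-[(triisopropylsilyl)oxy]benzofuran-3(2H)-one
Conditions: TIPSCl, imidazole, DMF, rt
Reagents that add atoms: triisopropylsilyl chloride, SMILES CC(C)[Si](Cl)(C(C)C)C(C)C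
Why: Silylation of a phenol; the bulky triisopropylsilyl group is chosen to survive carbonate, i-Bu2AlH and mild acid later, and imidazole is too weak a base to silylate the ring ketone as its enol.

Step 4
Reactants: 4 5-acetyl-6-[(triisopropylsilyl)oxy]benzofuran-3(2H)-one
Product: 5 5-(2-methyl-1,3-dioxolan-2-yl)-6-[(triisopropylsilyl)oxy]benzofuran-3(2H)-one
Conditions: TMSOCH2CH2OTMS (1.5 equiv), TMSOTf (5 mol%), CH2Cl2, −78 to −20 °C; pyridine quench
Reagents that add atoms: 1,2-bis(trimethylsilyloxy)ethane, SMILES C[Si](C)(C)OCCO[Si](C)(C)C
Why: Noyori ketalization under aprotic conditions; the acetyl group, pushed out of the ring plane by the flanking silyloxy group, should react ahead of the ring carbonyl, which is a planar vinylogous ester (conjugated with O1 and the para silyloxy group) and would have to become a strained spiro centre.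

Step 5
Reactants: 5 5-(2-methyl-1,3-dioxolan-2-yl)-6-[(triisopropylsilyl)oxy]benzofuran-3(2H)-one
Product: 6 (3R)-5-(2-methyl-1,3-dioxolan-2-yl)-6-[(triisopropylsilyl)oxy]-2,3-dihydrobenzofuran-3-ol
Conditions: RuCl(p-cymene)[(S,S)-TsDPEN] (1 mol%), HCO2H/Et3N (1:2, amine-rich), DMF, 40 °C
Reagents that add atoms: none
Why: Noyori asymmetric transfer hydrogenation of a cyclic aryl ketone; the aryl ring sits under the arene ligand in the usual transition state, so hydride reaches the face that gives the (3R) carbinol, and the amine-rich formate medium keeps the ketal intact.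

Step 6
Reactants: 6 (3R)-5-(2-methyl-1,3-dioxolan-2-yl)-6-[(triisopropylsilyl)oxy]-2,3-dihydrobenzofuran-3-ol; 7 2-(diethoxyphosphoryl)acetic acid
Product: 8 (3R)-5-(2-methyl-1,3-dioxolan-2-yl)-6-[(triisopropylsilyl)oxy]-2,3-dihydrobenzofuran-3-yl 2-(diethoxyphosphoryl)acetate
Conditions: DCC, DMAP (10 mol%), CH2Cl2, 0 °C to rt
Reagents that add atoms: none
Why: Steglich esterification, the usual way to phosphonoacetate esters; the acylation takes place at oxygen, so the C3 configuration is retained, and the neutral conditions avoid ionizing the benzylic carbinol.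

Step 7
Reactants: 8 (3R)-5-(2-methyl-1,3-dioxolan-2-yl)-6-[(triisopropylsilyl)oxy]-2,3-dihydrobenzofuran-3-yl 2-(diethoxyphosphoryl)acetate
Product: 9 (3R)-5-(2-methyl-1,3-dioxolan-2-yl)-6-[(triisopropylsilyl)oxy]-2,3-dihydrobenzofuran-3-yl 2-diazo-2-(diethoxyphosphoryl)acetate
Conditions: NaH, THF, 0 °C; then p-ABSA, 0 °C to rt
Reagents that add atoms: 4-acetamidobenzenesulfonyl azide, SMILES CC(=O)Nc1ccc(cc1)S(=O)(=O)N=[N+]=[N-]
Why: Regitz diazo transfer to the doubly activated methylene group of a phosphonoacetate; only that position is deprotonated, and ketal, silyl ether and the stereocentre take no part.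

Step 8
Reactants: 9 (3R)-5-(2-methyl-1,3-dioxolan-2-yl)-6-[(triisopropylsilyl)oxy]-2,3-dihydrobenzofuran-3-yl 2-diazo-2-(diethoxyphosphoryl)acetate
Product: 10 diethyl [(3R,3aS,8bR)-7-(2-methyl-1,3-dioxolan-2-yl)-2-oxo-6-[(triisopropylsilyl)oxy]-3,3a-dihydro-2H,8bH-furo[3,2-b]benzofuran-3-yl]phosphonate (cis-fused, phosphoryl group on the convex face)
Conditions: Rh2(OAc)4 (2 mol%), ClCH2CH2Cl, reflux, slow addition of 9
Reagents that add atoms: none
Why: Rh2(OAc)4 (a dimer of divalent rhodium) expels N2 from 9 and gives an electrophilic rhodium carbene flanked by the phosphoryl and ester groups. The carbene carbon engages the C2–H bond on the same face as the C3 ester oxygen in a concerted three-centre insertion, so the C–C bond forms with retention at C2. The closest known reaction type is the dirhodium tetracarboxylate-catalyzed 1,5 C–H insertion of α-diazo-α-(dialkoxyphosphoryl)acetates to α-phosphono-γ-butyrolactones, which is favoured next to an ether oxygen. The one ring closed is the γ-lactone, formed by C–C bond formation within a five-membered array (carbene carbon, carbonyl carbon, ester oxygen, C3, C2). The new stereocentre at C2 is controlled by C3: only the cis C2–H can be reached by the tethered carbene, hence the cis fusion and the configuration needed for 18; the phosphonate-bearing carbon is the second new centre, should settle with phosphorus on the convex face, and is erased in step 9. The step needs site selectivity for C2–H over C3–H (four-membered lactone) and over the aromatic ring; the lone pair on O1 makes C2–H the most hydridic bond within reach, the acyloxy group deactivates C3–H, and five-membered closure is preferred. Slow addition keeps carbene dimerization down.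

Step 9
Reactants: 10 diethyl [(3R,3aS,8bR)-7-(2-methyl-1,3-dioxolan-2-yl)-2-oxo-6-[(triisopropylsilyl)oxy]-3,3a-dihydro-2H,8bH-furo[3,2-b]benzofuran-3-yl]phosphonate
Product: 11 (3aR,8bR)-3-methylidene-7-(2-methyl-1,3-dioxolan-2-yl)-6-[(triisopropylsilyl)oxy]-3,3a-dihydro-2H,8bH-furo[3,2-b]benzofuran-2-one
Conditions: aq. HCHO (37%), K2CO3, THF, 0 °C to rt
Reagents that add atoms: formaldehyde, SMILES C=O
Why: Horner–Wadsworth–Emmons methylenation of an α-phosphono lactone; the carbanion forms under carbonate and is taken up at once by excess formaldehyde, and should it open the ring by loss of the O1 aryloxide, the phenoxide can only add back to the same face, so the cis fusion is not at stake.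

Step 10
Reactants: 11 (3aR,8bR)-3-methylidene-7-(2-methyl-1,3-dioxolan-2-yl)-6-[(triisopropylsilyl)oxy]-3,3a-dihydro-2H,8bH-furo[3,2-b]benzofuran-2-one
Product: 12 (2R,3R)-2-(3-hydroxyprop-1-en-2-yl)-5-(2-methyl-1,3-dioxolan-2-yl)-6-[(triisopropylsilyl)oxy]-2,3-dihydrobenzofuran-3-ol
Conditions: i-Bu2AlH (4 equiv), CH2Cl2, −78 to 0 °C; aq. KNaC4H4O6 work-up
Reagents that add atoms: none
Why: Exhaustive i-Bu2AlH reduction of a lactone through the lactol to the diol; hydride goes to the carbonyl (1,2) at low temperature in a non-coordinating solvent, which spares the exocyclic alkene, and ketal, silyl ether and both stereocentres are untouched.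

Step 11
Reactants: 12 (2R,3R)-2-(3-hydroxyprop-1-en-2-yl)-5-(2-methyl-1,3-dioxolan-2-yl)-6-[(triisopropylsilyl)oxy]-2,3-dihydrobenzofuran-3-ol
Product: 13 2-[(2R,3R)-3-hydroxy-5-(2-methyl-1,3-dioxolan-2-yl)-6-[(triisopropylsilyl)oxy]-2,3-dihydrobenzofuran-2-yl]prop-2-en-1-yl acetate
Conditions: AcCl (1.05 equiv), 2,4,6-collidine, CH2Cl2, −78 °C
Reagents that add atoms: acetyl chloride, SMILES CC(Cl)=O
Why: Selective acylation of a primary alcohol with acetyl chloride and a hindered pyridine base at low temperature; the C3 hydroxyl is secondary, benzylic and shielded by the cis C2 substituent.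

Step 12
Reactants: 13 2-[(2R,3R)-3-hydroxy-5-(2-methyl-1,3-dioxolan-2-yl)-6-[(triisopropylsilyl)oxy]-2,3-dihydrobenzofuran-2-yl]prop-2-en-1-yl acetate
Product: 14 2-[(2R,3R)-5-acetyl-3-hydroxy-6-[(triisopropylsilyl)oxy]-2,3-dihydrobenzofuran-2-yl]prop-2-en-1-yl acetate
Conditions: PPTS (0.2 equiv), acetone/H2O (10:1), rt
Reagents that add atoms: water, SMILES O
Why: Mild acid hydrolysis of a dioxolane; the ketal of an aryl ketone flanked by two oxygen donors opens far more readily than the C3 carbinol ionizes, and unveiling the acetyl group here lowers the electron density of the ring before the ionizable C3 ester is made.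

Step 13
Reactants: 14 2-[(2R,3R)-5-acetyl-3-hydroxy-6-[(triisopropylsilyl)oxy]-2,3-dihydrobenzofuran-2-yl]prop-2-en-1-yl acetate; 15 angelic acid [(Z)-2-methylbut-2-enoic acid]
Product: 17 (2R,3R)-2-(3-acetoxyprop-1-en-2-yl)-5-acetyl-6-[(triisopropylsilyl)oxy]-2,3-dihydrobenzofuran-3-yl (Z)-2-methylbut-2-enoate, via angelic 2,4,6-trichlorobenzoic anhydride 16 (not isolated)
Conditions: 15, 2,4,6-Cl3C6H2COCl, Et3N, toluene, rt; then 14, 75 °C
Reagents that add atoms: 2,4,6-trichlorobenzoyl chloride, SMILES O=C(Cl)c1c(Cl)cc(Cl)cc1Cl (its aroyl group is carried by 16 only)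
Why: Yamaguchi-type esterification through the preformed mixed anhydride, run without a nucleophilic catalyst because that is the protocol known to transfer the angeloyl group without Z to E isomerization; the alcohol attacks the unhindered angeloyl carbonyl, not the 2,6-dichlorinated aroyl one, and C3 reacts at oxygen with retention.

Step 14
Reactants: 17 (2R,3R)-2-(3-acetoxyprop-1-en-2-yl)-5-acetyl-6-[(triisopropylsilyl)oxy]-2,3-dihydrobenzofuran-3-yl (Z)-2-methylbut-2-enoate
Product: 18 (2R,3R)-2-(3-acetoxyprop-1-en-2-yl)-5-acetyl-6-hydroxy-2,3-dihydrobenzofuran-3-yl (Z)-2-methylbut-2-enoate (CNP0323250.1)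
Conditions: Bu4NF, AcOH (1:1), THF, 0 °C
Reagents that add atoms: none
Why: Fluoride cleavage of an aryl silyl ether that is ortho to a ketone and therefore labile; the acetic acid buffer means no free phenoxide (which could expel the para benzylic angelate) and no basic fluoride (which could attack or isomerize the esters), and the released phenol is held by the hydrogen bond to the acetyl group.

## Compound list

1 | 1,1'-(4,6-dihydroxy-1,3-phenylene)diethanone | CC(=O)c1cc(C(C)=O)c(O)cc1O | starting material
2 | 1-(5-acetyl-2,4-dihydroxyphenyl)-2-bromoethan-1-one | CC(=O)c1cc(C(=O)CBr)c(O)cc1O | intermediate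
3 | 5-acetyl-6-hydroxybenzofuran-3(2H)-one | CC(=O)c1cc2c(cc1O)OCC2=O | intermediate
4 | 5-acetyl-6-[(triisopropylsilyl)oxy]benzofuran-3(2H)-one | CC(=O)c1cc2c(cc1O[Si](C(C)C)(C(C)C)C(C)C)OCC2=O | intermediate
5 | 5-(2-methyl-1,3-dioxolan-2-yl)-6-[(triisopropylsilyl)oxy]benzofuran-3(2H)-one | CC1(OCCO1)c1cc2c(cc1O[Si](C(C)C)(C(C)C)C(C)C)OCC2=O | intermediate
6 | (3R)-5-(2-methyl-1,3-dioxolan-2-yl)-6-[(triisopropylsilyl)oxy]-2,3-dihydrobenzofuran-3-ol | O[C@H]1COc2cc(O[Si](C(C)C)(C(C)C)C(C)C)c(C3(C)OCCO3)cc21 | intermediate
7 | 2-(diethoxyphosphoryl)acetic acid | CCOP(=O)(CC(=O)O)OCC | starting material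
8 | (3R)-5-(2-methyl-1,3-dioxolan-2-yl)-6-[(triisopropylsilyl)oxy]-2,3-dihydrobenzofuran-3-yl 2-(diethoxyphosphoryl)acetate | CCOP(=O)(OCC)CC(=O)O[C@H]1COc2cc(O[Si](C(C)C)(C(C)C)C(C)C)c(C3(C)OCCO3)cc21 | intermediate
9 | (3R)-5-(2-methyl-1,3-dioxolan-2-yl)-6-[(triisopropylsilyl)oxy]-2,3-dihydrobenzofuran-3-yl 2-diazo-2-(diethoxyphosphoryl)acetate | CCOP(=O)(OCC)C(=[N+]=[N-])C(=O)O[C@H]1COc2cc(O[Si](C(C)C)(C(C)C)C(C)C)c(C3(C)OCCO3)cc21 | intermediate
10 | diethyl [(3R,3aS,8bR)-7-(2-methyl-1,3-dioxolan-2-yl)-2-oxo-6-[(triisopropylsilyl)oxy]-3,3a-dihydro-2H,8bH-furo[3,2-b]benzofuran-3-yl]phosphonate | CCOP(=O)(OCC)[C@H]1C(=O)O[C@@H]2c3cc(C4(C)OCCO4)c(O[Si](C(C)C)(C(C)C)C(C)C)cc3O[C@H]12 | intermediate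
11 | (3aR,8bR)-3-methylidene-7-(2-methyl-1,3-dioxolan-2-yl)-6-[(triisopropylsilyl)oxy]-3,3a-dihydro-2H,8bH-furo[3,2-b]benzofuran-2-one | C=C1C(=O)O[C@@H]2c3cc(C4(C)OCCO4)c(O[Si](C(C)C)(C(C)C)C(C)C)cc3O[C@H]12 | intermediate
12 | (2R,3R)-2-(3-hydroxyprop-1-en-2-yl)-5-(2-methyl-1,3-dioxolan-2-yl)-6-[(triisopropylsilyl)oxy]-2,3-dihydrobenzofuran-3-ol | C=C(CO)[C@H]1Oc2cc(O[Si](C(C)C)(C(C)C)C(C)C)c(C3(C)OCCO3)cc2[C@H]1O | intermediate
13 | 2-[(2R,3R)-3-hydroxy-5-(2-methyl-1,3-dioxolan-2-yl)-6-[(triisopropylsilyl)oxy]-2,3-dihydrobenzofuran-2-yl]prop-2-en-1-yl acetate | C=C(COC(C)=O)[C@H]1Oc2cc(O[Si](C(C)C)(C(C)C)C(C)C)c(C3(C)OCCO3)cc2[C@H]1O | intermediate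
14 | 2-[(2R,3R)-5-acetyl-3-hydroxy-6-[(triisopropylsilyl)oxy]-2,3-dihydrobenzofuran-2-yl]prop-2-en-1-yl acetate | C=C(COC(C)=O)[C@H]1Oc2cc(O[Si](C(C)C)(C(C)C)C(C)C)c(C(C)=O)cc2[C@H]1O | intermediate
15 | angelic acid, (Z)-2-methylbut-2-enoic acid | C/C=C(/C)C(=O)O | starting material
16 | (Z)-2-methylbut-2-enoic 2,4,6-trichlorobenzoic anhydride | C/C=C(/C)C(=O)OC(=O)c1c(Cl)cc(Cl)cc1Cl | intermediate
17 | (2R,3R)-2-(3-acetoxyprop-1-en-2-yl)-5-acetyl-6-[(triisopropylsilyl)oxy]-2,3-dihydrobenzofuran-3-yl (Z)-2-methylbut-2-enoate | C=C(COC(C)=O)[C@H]1Oc2cc(O[Si](C(C)C)(C(C)C)C(C)C)c(C(C)=O)cc2[C@H]1OC(=O)/C(C)=C\C | intermediate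
18 | (2R,3R)-2-(3-acetoxyprop-1-en-2-yl)-5-acetyl-6-hydroxy-2,3-dihydrobenzofuran-3-yl (Z)-2-methylbut-2-enoate | C=C(COC(C)=O)[C@H]1Oc2cc(O)c(C(C)=O)cc2[C@H]1OC(=O)/C(C)=C\C | target

## Step count and least certain steps

Total: 14 steps. Longest linear sequence: 14 steps (1 to 18); acids 7 and 15 enter in single steps.

**Step 8 (key step).** The carbene may be diverted from C2–H. It could insert into the benzylic C3–H bond on the ester-bearing carbon to give a β-lactone. It could also add to the electron-rich arene, which a strongly electrophilic doubly acceptor-substituted carbene tolerates poorly.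

The fallback keeps the C–H insertion but changes the carbene class, the catalyst class and the origin of the methylene carbon. It sets out from alcohol 6 and returns at 11:

- Acylation of 6 with bromoacetyl bromide and pyridine would give (3R)-5-(2-methyl-1,3-dioxolan-2-yl)-6-[(triisopropylsilyl)oxy]-2,3-dihydrobenzofuran-3-yl 2-bromoacetate F1.
- N,N'-Ditosylhydrazine and DBU would convert it into the corresponding 2-diazoacetate F2.
- Rh2(NHCOCH3)4 (dirhodium tetraacetamidate, divalent rhodium) in CH2Cl2 at reflux is more selective for five-membered C–H insertion next to ether oxygen than the tetraacetate. It should give (3aR,8bR)-7-(2-methyl-1,3-dioxolan-2-yl)-6-[(triisopropylsilyl)oxy]-3,3a-dihydro-2H,8bH-furo[3,2-b]benzofuran-2-one F3.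
- Condensation with tert-butoxybis(dimethylamino)methane would give the (E)-3-[(dimethylamino)methylidene] lactone F4.
- Conjugate reduction with i-Bu2AlH at −78 °C, followed by loss of dimethylamine on work-up, would deliver 11.

**Step 4.** The two aryl ketone carbonyls may be told apart poorly. The result would be ketalization of the ring carbonyl as well, or acid-induced self-condensation of the enolizable coumaranone.

The fallback hides the ring ketone as its aromatic enol ester. It sets out from 3 and returns at 5:

- Ac2O and pyridine would give 5-acetylbenzofuran-3,6-diyl diacetate F5, in which only the acetyl carbonyl remains.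
- The same silyl-glycol ketalization would give 5-(2-methyl-1,3-dioxolan-2-yl)benzofuran-3,6-diyl diacetate F6.
- K2CO3 in MeOH would remove both acetates to 6-hydroxy-5-(2-methyl-1,3-dioxolan-2-yl)benzofuran-3(2H)-one F7.
- Silylation with TIPSCl and imidazole would give 5.

**Step 13.** The angeloyl group may isomerize to the tigloyl group during activation and heating. Acylation of the hindered C3 hydroxyl may also be slow enough for acetyl migration or ionization at C3 to intervene.

The fallback builds the Z alkene on the ester and does not transfer it. It sets out from 14 and returns at 17: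

- Steglich esterification of 14 with 2-[bis(2,2,2-trifluoroethoxy)phosphoryl]propanoic acid would give (2R,3R)-2-(3-acetoxyprop-1-en-2-yl)-5-acetyl-6-[(triisopropylsilyl)oxy]-2,3-dihydrobenzofuran-3-yl 2-[bis(2,2,2-trifluoroethoxy)phosphoryl]propanoate F8, as a mixture of epimers at the phosphonate carbon.
- Still–Gennari olefination with acetaldehyde (KN(SiMe3)2, 18-crown-6, THF, −78 °C) would give the Z-configured angelate 17.

**Step 5.** The ring carbonyl is a deactivated vinylogous ester, so hydride transfer may be slow or poorly face-selective. Prolonged exposure to the formate medium could also cost the ketal.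

The fallback replaces transfer hydrogenation by a Corey–Bakshi–Shibata reduction. The (R)-2-methyl-CBS-oxazaborolidine with BH3·SMe2 in THF should give the same facial sense, by analogy with 1-indanone. It sets out from 5 and returns at 6 without any new compound.

## Further compounds

F1 | step 8 | (3R)-5-(2-methyl-1,3-dioxolan-2-yl)-6-[(triisopropylsilyl)oxy]-2,3-dihydrobenzofuran-3-yl 2-bromoacetate | BrCC(=O)O[C@H]1COc2cc(O[Si](C(C)C)(C(C)C)C(C)C)c(C3(C)OCCO3)cc21
F2 | step 8 | (3R)-5-(2-methyl-1,3-dioxolan-2-yl)-6-[(triisopropylsilyl)oxy]-2,3-dihydrobenzofuran-3-yl 2-diazoacetate | [N-]=[N+]=CC(=O)O[C@H]1COc2cc(O[Si](C(C)C)(C(C)C)C(C)C)c(C3(C)OCCO3)cc21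
F3 | step 8 | (3aR,8bR)-7-(2-methyl-1,3-dioxolan-2-yl)-6-[(triisopropylsilyl)oxy]-3,3a-dihydro-2H,8bH-furo[3,2-b]benzofuran-2-one | C1C(=O)O[C@@H]2c3cc(C4(C)OCCO4)c(O[Si](C(C)C)(C(C)C)C(C)C)cc3O[C@H]12
F4 | step 8 | (3aR,8bR,E)-3-[(dimethylamino)methylidene]-7-(2-methyl-1,3-dioxolan-2-yl)-6-[(triisopropylsilyl)oxy]-3,3a-dihydro-2H,8bH-furo[3,2-b]benzofuran-2-one | CN(C)/C=C1/C(=O)O[C@@H]2c3cc(C4(C)OCCO4)c(O[Si](C(C)C)(C(C)C)C(C)C)cc3O[C@H]12
F5 | step 4 | 5-acetylbenzofuran-3,6-diyl diacetate | CC(=O)Oc1coc2cc(OC(C)=O)c(C(C)=O)cc12
F6 | step 4 | 5-(2-methyl-1,3-dioxolan-2-yl)benzofuran-3,6-diyl diacetate | CC(=O)Oc1coc2cc(OC(C)=O)c(C3(C)OCCO3)cc12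
F7 | step 4 | 6-hydroxy-5-(2-methyl-1,3-dioxolan-2-yl)benzofuran-3(2H)-one | CC1(OCCO1)c1cc2c(cc1O)OCC2=O
F8 | step 13 | (2R,3R)-2-(3-acetoxyprop-1-en-2-yl)-5-acetyl-6-[(triisopropylsilyl)oxy]-2,3-dihydrobenzofuran-3-yl 2-[bis(2,2,2-trifluoroethoxy)phosphoryl]propanoate | C=C(COC(C)=O)[C@H]1Oc2cc(O[Si](C(C)C)(C(C)C)C(C)C)c(C(C)=O)cc2[C@H]1OC(=O)C(C)P(=O)(OCC(F)(F)F)OCC(F)(F)F
F0 | step 5 | none | none
A1 | alternative 1 | (3R,4R)-6-acetyl-7-[(tert-butyldimethylsilyl)oxy]-3-hydroxy-2,2-dimethylchroman-4-yl (Z)-2-methylbut-2-enoate | CC1(C)Oc2cc(O[Si](C)(C)C(C)(C)C)c(C(C)=O)cc2[C@@H](OC(=O)/C(C)=C\C)[C@H]1O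
A2 | alternative 1 | (2R,3R)-5-acetyl-6-[(tert-butyldimethylsilyl)oxy]-2-(prop-1-en-2-yl)-2,3-dihydrobenzofuran-3-yl (Z)-2-methylbut-2-enoate | C=C(C)[C@H]1Oc2cc(O[Si](C)(C)C(C)(C)C)c(C(C)=O)cc2[C@H]1OC(=O)/C(C)=C\C
A3 | alternative 2 | (Z)-3-methyl-8-(2-methyl-1,3-dioxolan-2-yl)-9-[(triisopropylsilyl)oxy]-4H,6H-benzo[b][1,5]dioxocine | C/C1=C/Oc2cc(O[Si](C(C)C)(C(C)C)C(C)C)c(C3(C)OCCO3)cc2COC1
A4 | alternative 2 | (2R,3R)-5-(2-methyl-1,3-dioxolan-2-yl)-2-(prop-1-en-2-yl)-6-[(triisopropylsilyl)oxy]-2,3-dihydrobenzofuran-3-ol | C=C(C)[C@H]1Oc2cc(O[Si](C(C)C)(C(C)C)C(C)C)c(C3(C)OCCO3)cc2[C@H]1O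
A5 | alternative 3 | 2-[(2S)-5-(2-methyl-1,3-dioxolan-2-yl)-6-[(triisopropylsilyl)oxy]-2,3-dihydrobenzofuran-2-yl]prop-2-enoic acid | C=C(C(=O)O)[C@@H]1Cc2cc(C3(C)OCCO3)c(O[Si](C(C)C)(C(C)C)C(C)C)cc2O1
A6 | alternative 3 | (3aR,8bR)-3-methylidene-7-(2-methyl-1,3-dioxolan-2-yl)-6-[(triisopropylsilyl)oxy]-3,3a-dihydro-2H,8bH-furo[3,2-b]benzofuran-2-one (identical with 11) | C=C1C(=O)O[C@@H]2c3cc(C4(C)OCCO4)c(O[Si](C(C)C)(C(C)C)C(C)C)cc3O[C@H]12
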